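All runs are calculated with made-up constants; scatter was added.

The amounts in the alpha run, which is the very flask asked about, keep step: substrate lost and target gained agree within the scatter, so the dispute concerns the pace of one conversion under the enzyme.

| flask | substrate | enzyme | remark | time |
|---|---|---|---|---|
| alpha | 0.20 M | 1.4 µM | the very flask that is asked about, followed so far |  |
| flask | 0.20 M | 1.4 µM |  | 6.0 h |

- alpha (time / min: target / %, substrate / %): 8.00: 3.6, 98.4; 20.0: 6.0, 94.2; 50.0: 14.0, 87.1; 120: 34.5, 65.9

(readings scatter by 1 percentage point)



* amount of target in percent of the substrate charged, at 40 min, 2.0 h and 6.0 h

Two chemists read these amounts differently. The first holds that the pace is fixed, zero order in c_substrate. She divides 120 min by the reading 34.5% and gets 5.80 h, the emptying time, that is, the time in which the whole charge would turn into target at the pace read so far. The scatter of that reading moves it by 0.168 h. The reading at 50.0 min gives 5.95 h, the same within its larger scatter. Her reckoning gives 11.5% at 40 min, 34.5% at 2.0 h, and at 6.0 h, which is 1.03 emptying times, a finished charge.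

The second chemist, who made the forecast, expects the pace to fall. On a logarithmic scale a first-order flask gives one constant at every reading, and the substrate readings give 0.166 h⁻¹ at 50.0 min and 0.209 h⁻¹ at 120 min. These part by more than the 0.0138 h⁻¹ that scatter gives the first of them, which counts mildly against a strict first order; held to the end, the later constant gives 71.4%. The forecast stands above that, at 11.3%, 34% and 85%, with the warning: “Falling saturation, product inhibition, enzyme decay or an equilibrium limit would all lower the yield”. At 6.0 h it differs from the first chemist's finished charge.

The flask gives 11.2%, 33.3% and 94.9%, which at 6.0 h lies nearer to the finished charge than to the forecast.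

    substrate + enzyme → target + enzyme, rate k1*[substrate]*[enzyme]/(1 + ([substrate]/Km1)) (5.70 mM, k = 1200 M⁻¹ s⁻¹)

After 1.03 emptying times the flask still holds 5.1% of its substrate. That shortfall of 5.1 percentage points comes from the crowding by c_substrate in the law together with the length of the run: with the crowding taken away, the target at 6.0 h is 100%. In this law the first-order view belongs to c_substrate well under 5.7 mM, and the flask at 6.0 h still holds 10.1 mM. The flask at 60.0 h, ten times the emptying time, stands at 100% target.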